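## Assumptions

- The target SMILES has no stereocentres. The biaryl has only two ortho substituents, so the axis is not configurationally stable, and the "single enantiomer" clause is moot.
- Giganteone A is a malabaricone C unit whose catechol ring carbon C6 (para to a catechol O, ortho to the chain) is bonded to C3' of the resorcinol ring of a second malabaricone C unit.
- All eight phenols are carried as methyl ethers and released at the end.

## Retrosynthetic overview

1. Giganteone A comes from global BBr3 demethylation of its octamethyl ether, which comes from hydrogenation of a styrenyl C=C.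
2. The biaryl bond and the ring-A chain are formed together in one Pd/norbornene (Catellani-type) three-component coupling, which is the proposed new step. The components are 4-iodoveratrole, an aryl bromide that already carries the ring-B ketone and ring D, and a terminal-alkene aryl ketone that carries ring C.
3. Both ketones come from Grignard addition to a 2,6-dimethoxybenzaldehyde followed by oxidation. The ω-veratryl-octyl Grignard comes from a B-alkyl Suzuki coupling.
4. All four aromatic rings are pre-formed; the only C–C bond formations are two Grignard additions, one B-alkyl Suzuki coupling, the Catellani coupling and the hydrogenation.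

## Route

**Step 1**
Reactants: 1 (2,6-dimethoxybenzaldehyde); 2 (8-bromo-1-octene)
Product: 3, 1-(2,6-dimethoxyphenyl)non-8-en-1-ol
Conditions: (a) Mg, I2 (cat.), THF, reflux, to form the Grignard from 2; (b) add 1, 0 °C → rt; (c) aq. NH4Cl
Reagents that add atoms: none (the C8 chain comes from 2)
Why: Grignard 1,2-addition to an aldehyde. The alkene is inert and the new carbinol carbon is not a stereocentre that matters, because it is oxidised in Step 2.

**Step 2**
Reactants: 3
Product: 4, 1-(2,6-dimethoxyphenyl)non-8-en-1-one (the alkene partner for Step 7)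
Conditions: Dess–Martin periodinane, NaHCO3, CH2Cl2, rt
Reagents that add atoms: none
Why: DMP oxidation of a secondary benzylic alcohol to the ketone, with the terminal alkene and aryl ethers untouched.

**Step 3**
Reactants: 1
Product: 5, 3-bromo-2,6-dimethoxybenzaldehyde
Conditions: NBS, MeCN, 0 °C → rt, dark
Reagents that add atoms: NBS, O=C1CCC(=O)N1Br (leaves Br)
Why: Electrophilic aromatic bromination. C3 is ortho to one OMe, para to the other and meta to the CHO, so it is the only activated position.

**Step 4**
Reactants: 2 (8-bromo-1-octene); 6 (4-bromo-1,2-dimethoxybenzene)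
Product: 7, 4-(8-bromooctyl)-1,2-dimethoxybenzene
Conditions: (a) 9-BBN dimer, THF, rt; (b) 6, Pd(dppf)Cl2 (3 mol%), aq. K3PO4, THF, 60 °C
Reagents that add atoms: none
Why: Hydroboration followed by B-alkyl Suzuki–Miyaura coupling. The aryl C–Br couples much faster than the primary alkyl C–Br, which is retained for Step 5.

**Step 5**
Reactants: 7; 5
Product: 8, 1-(3-bromo-2,6-dimethoxyphenyl)-9-(3,4-dimethoxyphenyl)nonan-1-ol
Conditions: (a) Mg, I2 (cat.), THF, reflux, to pre-form the Grignard from 7; (b) add 5, −10 °C → rt; (c) aq. NH4Cl
Reagents that add atoms: none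
Why: Grignard addition to an aldehyde. The alkyl Grignard does not exchange with the aryl bromide at or below rt, and the ortho-OMe groups chelate Mg and assist addition.

**Step 6**
Reactants: 8
Product: 9, 1-(3-bromo-2,6-dimethoxyphenyl)-9-(3,4-dimethoxyphenyl)nonan-1-one (the aryl bromide partner for Step 7)
Conditions: Dess–Martin periodinane, NaHCO3, CH2Cl2, rt
Reagents that add atoms: none
Why: DMP oxidation of the hindered benzylic alcohol; the Ar–Br is unaffected.

**Step 7**
Reactants: 9; 4; 10 (4-iodo-1,2-dimethoxybenzene, 4-iodoveratrole)
Product: 11, the (E)-styrenyl octamethyl ether: 1-(2,6-dimethoxyphenyl)-9-[2-(3-acyl-2,4-dimethoxyphenyl)-4,5-dimethoxyphenyl]non-8-en-1-one, where the 3-acyl group is the 9-(3,4-dimethoxyphenyl)nonanoyl chain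
Conditions: Pd(OAc)2 (10 mol%), tri(2-furyl)phosphine (24 mol%), norbornene (2 equiv), K2CO3 (3 equiv), DMF, 100 °C, N2, 24 h. Stoichiometry: 10 (1.0 equiv), 9 (1.3 equiv), 4 (2.0 equiv).
Reagents that add atoms: none (norbornene is a transient mediator and is not retained)
Why: Proposed new method: Catellani-type Pd/norbornene cooperative catalysis.
- Oxidative addition of 10, norbornene insertion and carbonate-assisted ortho C–H palladation at the less hindered C5–H (para to OMe) give an aryl-norbornyl palladacycle.
- Oxidative addition of the ortho-alkoxy aryl bromide 9 (the ortho-OMe plays the role of the usual ortho substituent) gives Pd(IV), and C–C reductive elimination forms the biaryl bond.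
- β-Carbon elimination expels norbornene, and the ipso aryl-Pd undergoes Mizoroki–Heck termination with the terminal alkene of 4, giving the linear E-styrene.
- The closest known reaction is Catellani ortho-arylation/ipso-Heck. The novelty is its use on an electron-rich, ortho-OMe, ketone-bearing aryl bromide and a ketone-containing unactivated alkene, building the hindered tetra-oxygenated biaryl and the ring-A chain in one operation.
- No stereocentre is formed; the alkene geometry is erased in Step 8.

**Step 8**
Reactants: 11
Product: 12, octamethyl giganteone A: 1-(2,6-dimethoxyphenyl)-9-[2-(3-{9-(3,4-dimethoxyphenyl)nonanoyl}-2,4-dimethoxyphenyl)-4,5-dimethoxyphenyl]nonan-1-one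
Conditions: H2 (1 atm), 10% Pd/C, EtOAc, rt
Reagents that add atoms: none (only H added)
Why: Catalytic hydrogenation of the styrenyl C=C. No aryl halide remains (both Br and I were consumed in Step 7), and the twisted 2,6-dimethoxyaryl ketones and aryl ethers are inert.

**Step 9**
Reactants: 12
Product: 13, giganteone A
Conditions: BBr3 (1 M in CH2Cl2, 20 equiv), CH2Cl2, −78 °C → rt, 18 h; quench with MeOH at 0 °C; degassed solvents, Ar
Reagents that add atoms: none (B–O bonds are cleaved on quench, leaving OH)
Why: BBr3 demethylation of all eight aryl methyl ethers. The flanking ketones chelate boron and assist cleavage of the ortho OMe groups, and the aryl ketones and alkyl chains survive.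

## Compound list

| No. | Name | SMILES | Role |
|---|---|---|---|
| 1 | 2,6-dimethoxybenzaldehyde | COc1cccc(OC)c1C=O | starting material |
| 2 | 8-bromo-1-octene | C=CCCCCCCBr | starting material |
| 3 | 1-(2,6-dimethoxyphenyl)non-8-en-1-ol | C=CCCCCCCC(O)c1c(OC)cccc1OC | intermediate |
| 4 | 1-(2,6-dimethoxyphenyl)non-8-en-1-one | C=CCCCCCCC(=O)c1c(OC)cccc1OC | intermediate |
| 5 | 3-bromo-2,6-dimethoxybenzaldehyde | COc1ccc(Br)c(OC)c1C=O | intermediate |
| 6 | 4-bromo-1,2-dimethoxybenzene | COc1ccc(Br)cc1OC | starting material |
| 7 | 4-(8-bromooctyl)-1,2-dimethoxybenzene | COc1ccc(CCCCCCCCBr)cc1OC | intermediate |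
| 8 | 1-(3-bromo-2,6-dimethoxyphenyl)-9-(3,4-dimethoxyphenyl)nonan-1-ol | COc1ccc(CCCCCCCCC(O)c2c(OC)ccc(Br)c2OC)cc1OC | intermediate |
| 9 | 1-(3-bromo-2,6-dimethoxyphenyl)-9-(3,4-dimethoxyphenyl)nonan-1-one | COc1ccc(CCCCCCCCC(=O)c2c(OC)ccc(Br)c2OC)cc1OC | intermediate |
| 10 | 4-iodo-1,2-dimethoxybenzene | COc1ccc(I)cc1OC | starting material |
| 11 | (E)-styrenyl octamethyl ether (Catellani product) | COc1cc(/C=C/CCCCCCC(=O)c2c(OC)cccc2OC)c(cc1OC)-c1ccc(OC)c(C(=O)CCCCCCCCc2ccc(OC)c(OC)c2)c1OC | intermediate |
| 12 | octamethyl giganteone A | COc1cc(CCCCCCCCC(=O)c2c(OC)cccc2OC)c(cc1OC)-c1ccc(OC)c(C(=O)CCCCCCCCc2ccc(OC)c(OC)c2)c1OC | intermediate |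
| 13 | giganteone A | O=C(CCCCCCCCc1cc(O)c(O)cc1-c1ccc(O)c(C(=O)CCCCCCCCc2ccc(O)c(O)c2)c1O)c1c(O)cccc1O | target |

## Totals

Total steps: 9. Longest linear sequence: 6 (for example 1 → 5 → 8 → 9 → 11 → 12 → 13).

## Three steps most likely to fail

1. **Step 7 (proposed new Catellani coupling).** Electron-rich ortho-OMe aryl bromides are poor Pd(IV) precursors, and competing direct Heck reaction or 2,6-diarylation are possible.
   Fallback, which changes the approach to a stepwise Suzuki route:
   - Make 1-(2,6-dimethoxyphenyl)-9-(3,4-dimethoxyphenyl)nonan-1-one by adding the Grignard from 7 to 1 and oxidising with DMP.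
   - Brominate the veratryl ring selectively with NBS.
   - Convert 9 to its pinacol boronate by Miyaura borylation.
   - Couple the two fragments by Suzuki–Miyaura (Pd/SPhos, K3PO4) to give 12.
2. **Step 9 (eight-fold BBr3 demethylation).** Incomplete cleavage, or decomposition of the electron-rich catechols.
   Fallback: rebuild the sequence with MOM ethers in place of methyl ethers (MOM-protected versions of 1, 5 and 6), then remove them at the end with HCl/MeOH.
3. **Step 4 (B-alkyl Suzuki coupling on an ω-bromoalkyl-9-BBN).** The alkyl bromide may compete or hydrolyse.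
   Fallback: make 7 by Friedel–Crafts acylation of veratrole with 8-bromooctanoyl chloride (AlCl3), then reduce the aryl ketone with Et3SiH/TFA.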